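Colupulone's ring (C1 monoprenyl, C2, C3 gem-diprenyl, C4, C5 acyl, C6) is cut into a four-carbon cyclobutenone (C2, C5, C4, C3) and a two-carbon siloxyalkyne (C1, C6). One light-triggered, then thermal pericyclic cascade forms C1–C2 and C5–C6, re-forms C2–C3 and delivers the cyclohexa-2,4-dienone with every carbon substituent in place. It exploits two features of the ring: the only sp3 atom, C3, is quaternary with two identical prenyl groups, so the dienone cannot aromatise and no stereocentre arises, and the oxygen atoms occupy the alternate positions C2, C4 and C6. The precursor is a 3-ethoxy-4,4-diprenylcyclobutenone whose C5 substituent is the acyl group masked as a silylated carbinol.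

Key step: step 7

Remarks on the chemistry: the carbinol carbon of 10, 11, 13 and 18–22 is carried as a racemate (19 as a diastereomer mixture). This centre is erased in step 9 and needs no control. Colupulone is a set of rapidly interconverting enol tautomers; step 10 gives this set, and the SMILES of 24 shows the tautomer of the target. The cyclobutenone is opened with light because a 3-alkoxy-4,4-dialkylcyclobutenone is expected to open thermally only at temperatures that endanger the prenyl groups.

Step 1
Reactants: 1 diethyl malonate; 2 prenyl bromide (1-bromo-3-methylbut-2-ene)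
Product: 3 diethyl 2,2-bis(3-methylbut-2-enyl)propanedioate
Conditions: NaH (2.2 equiv), 2 (2.3 equiv), THF/DMF, 0 → 20 °C
Reagents that add atoms: none
Why: Double SN2 alkylation of the malonate enolate with a reactive primary allylic bromide (malonic ester synthesis) should give the gem-diprenyl diester without forming a stereocentre.

Step 2
Reactants: 3 diethyl 2,2-bis(3-methylbut-2-enyl)propanedioate
Product: 5 5-methyl-2-(3-methylbut-2-enyl)hex-4-enoic acid, via diprenylmalonic acid 4 (not isolated)
Conditions: KOH, EtOH/H2O, reflux; cold 1 M HCl, extraction; pyridine, 115 °C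
Reagents that add atoms: potassium hydroxide [K+].[OH-]
Why: Saponification of both esters followed by decarboxylation of the malonic acid (malonic ester synthesis) should give the diprenylacetic acid, the decarboxylation being run in pyridine so that no strong acid meets the trisubstituted alkenes.

Step 3
Reactants: 5 5-methyl-2-(3-methylbut-2-enyl)hex-4-enoic acid
Product: 6 5-methyl-2-(3-methylbut-2-enyl)hex-4-enoyl chloride
Conditions: (COCl)2, DMF (cat.), CH2Cl2, 0 → 20 °C; volatiles removed, used crude
Reagents that add atoms: oxalyl chloride O=C(Cl)C(=O)Cl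
Why: Vilsmeier-type activation of the acid by oxalyl chloride and catalytic DMF is a standard acid chloride formation that acids carrying prenyl groups tolerate at or below room temperature.

Step 4
Reactants: 7 ethoxyacetylene (ethoxyethyne); 8 isobutyraldehyde (2-methylpropanal)
Product: 11 triethyl[(1-ethoxy-4-methylpent-1-yn-3-yl)oxy]silane (racemic), via lithium ethoxyacetylide 9 (not isolated), via lithium propargylic alkoxide 10 (not isolated)
Conditions: n-BuLi, THF, −78 °C; 8; Et3SiCl, DMAP (cat.), −78 → 20 °C; NaHCO3 work-up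
Reagents that add atoms: chlorotriethylsilane CC[Si](Cl)(CC)CC
Why: 1,2-Addition of the lithium acetylide to the aldehyde and O-silylation of the alkoxide in the same flask avoid isolating the acid-sensitive ethoxyalkynyl carbinol (prone to Meyer–Schuster rearrangement); the carbinol centre forms as a racemate, which suffices because it is oxidised in step 9.

Step 5
Reactants: 6 5-methyl-2-(3-methylbut-2-enyl)hex-4-enoyl chloride; 11 triethyl[(1-ethoxy-4-methylpent-1-yn-3-yl)oxy]silane
Product: 13 3-ethoxy-4,4-bis(3-methylbut-2-enyl)-2-[2-methyl-1-(triethylsilyloxy)propyl]cyclobut-2-en-1-one (racemic), via diprenylketene 12 (not isolated)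
Conditions: Et3N, THF, 50 °C; filtration under argon; 11, 20 → 40 °C
Reagents that add atoms: none
Why: Dehydrochlorination of the α,α-disubstituted acid chloride gives the dialkylketene, which should undergo the known regioselective ketene–alkoxyalkyne [2+2] cycloaddition, the ketene carbonyl carbon joining the nucleophilic β-carbon of the ynol ether and the diprenyl carbon joining the ethoxy carbon; removing the ammonium salt first protects the ynol ether.

Step 6
Reactants: 14 ethyl 4-methylpent-3-enoate
Product: 17 triisopropyl(5-methylhex-4-en-1-ynyloxy)silane, via dibromomethyl ester adduct 15 (not isolated), via lithium ynolate 16 (not isolated)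
Conditions: CH2Br2, lithium 2,2,6,6-tetramethylpiperidide, THF, −78 °C; 14; n-BuLi, LiN(SiMe3)2, −78 → 0 °C; iPr3SiCl, −78 → 20 °C
Reagents that add atoms: dibromomethane BrCBr; chlorotriisopropylsilane CC(C)[Si](Cl)(C(C)C)C(C)C
Why: Kowalski ester homologation: LiCHBr2 adds to the ester, the derived bromo-lithio enolate rearranges by 1,2-shift of the prenyl group to the lithium ynolate, and the bulky silyl chloride should silylate this on oxygen to give the siloxyalkyne.

Step 7
Reactants: 13 3-ethoxy-4,4-bis(3-methylbut-2-enyl)-2-[2-methyl-1-(triethylsilyloxy)propyl]cyclobut-2-en-1-one; 17 triisopropyl(5-methylhex-4-en-1-ynyloxy)silane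
Product: 21 5-ethoxy-2,6,6-tris(3-methylbut-2-enyl)-4-[2-methyl-1-(triethylsilyloxy)propyl]-3-(triisopropylsilyloxy)cyclohexa-2,4-dien-1-one (racemic), via vinylketene 18 (not isolated), via 4-vinylcyclobutenone 19 (not isolated), via dienylketene 20 (not isolated)
Conditions: 17 (2 equiv), hν (300 nm), degassed PhMe (1 M), 20 °C; then 80 °C, dark
Reagents that add atoms: none
Why: Proposed new method: light opens 13 by 4π electrocyclic cleavage of C2–C3 to vinylketene 18, whose carbonyl carbon C2 is attacked by the nucleophilic, prenyl-bearing carbon C1 of 17 while its α-carbon C5 bonds to the siloxy carbon C6, giving 4-vinylcyclobutenone 19, which at 80 °C opens to dienylketene 20 and closes between C2 and the diprenyl terminus C3. The closest known reaction types are the Danheiser benzannulation of cyclobutenones with siloxyalkynes and the thermal reclosure of dienylketenes to 6,6-disubstituted cyclohexa-2,4-dienones. The six-membered ring is closed by a thermal disrotatory 6π electrocyclisation that forms C2–C3 after the [2+2] has joined C1–C2 and C5–C6. No stereocentre is created, because C3 carries two identical prenyl groups and the carbinol centre is only carried through as a racemate. The step needs regioselectivity in the [2+2], which the polarisation of the siloxyalkyne secures, and a cis relation of ketene and vinyl group in 20, which is reached because the opening of 19 is reversible while the 6π closure is not. Because C3 is quaternary, the dienone cannot tautomerise to a phenol and the cascade should stop at 21.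

Step 8
Reactants: 21 5-ethoxy-2,6,6-tris(3-methylbut-2-enyl)-4-[2-methyl-1-(triethylsilyloxy)propyl]-3-(triisopropylsilyloxy)cyclohexa-2,4-dien-1-one
Product: 22 5-ethoxy-3-hydroxy-4-(1-hydroxy-2-methylpropyl)-2,6,6-tris(3-methylbut-2-enyl)cyclohexa-2,4-dien-1-one (racemic)
Conditions: Bu4NF, AcOH, THF, 0 → 20 °C (argon)
Reagents that add atoms: none
Why: Fluoride-mediated desilylation should cleave both the secondary triethylsilyl ether and the silyl vinylogous ester, the acetic acid buffer keeping the medium near neutral so that the carbinol, which is allylic to the enol ether, is not ionised.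

Step 9
Reactants: 22 5-ethoxy-3-hydroxy-4-(1-hydroxy-2-methylpropyl)-2,6,6-tris(3-methylbut-2-enyl)cyclohexa-2,4-dien-1-one
Product: 23 5-ethoxy-3-hydroxy-4-(2-methylpropanoyl)-2,6,6-tris(3-methylbut-2-enyl)cyclohexa-2,4-dien-1-one
Conditions: Dess–Martin periodinane (1.1 equiv), pyridine, CH2Cl2, 0 °C (argon)
Reagents that add atoms: none
Why: Dess–Martin oxidation of the secondary allylic carbinol is fast at 0 °C, pyridine takes up the acetic acid formed, and one equivalent at low temperature should spare the enolised β-dicarbonyl unit and the prenyl alkenes; the only stereocentre is removed here.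

Step 10
Reactants: 23 5-ethoxy-3-hydroxy-4-(2-methylpropanoyl)-2,6,6-tris(3-methylbut-2-enyl)cyclohexa-2,4-dien-1-one
Product: 24 colupulone, 3,5-dihydroxy-2-(2-methylpropanoyl)-4,6,6-tris(3-methylbut-2-enyl)cyclohexa-2,4-dien-1-one
Conditions: LiOH, THF/H2O, 50 °C (argon); cold 1 M HCl to pH 3
Reagents that add atoms: lithium hydroxide [Li+].[OH-]
Why: Hydroxide should add to C4, the β-carbon of the acyl-activated vinylogous ethyl ester, and expel ethoxide (addition–elimination hydrolysis of a vinylogous ester, the usual unmasking of acylphloroglucinol-type triketones), and acidification gives colupulone as its enolised tautomers.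

Compound list
1 | diethyl malonate | CCOC(=O)CC(=O)OCC | starting material
2 | prenyl bromide (1-bromo-3-methylbut-2-ene) | CC(C)=CCBr | starting material
3 | diethyl 2,2-bis(3-methylbut-2-enyl)propanedioate | CCOC(=O)C(CC=C(C)C)(CC=C(C)C)C(=O)OCC | intermediate
4 | 2,2-bis(3-methylbut-2-enyl)propanedioic acid (diprenylmalonic acid) | OC(=O)C(CC=C(C)C)(CC=C(C)C)C(=O)O | intermediate
5 | 5-methyl-2-(3-methylbut-2-enyl)hex-4-enoic acid | CC(C)=CCC(CC=C(C)C)C(=O)O | intermediate
6 | 5-methyl-2-(3-methylbut-2-enyl)hex-4-enoyl chloride | CC(C)=CCC(CC=C(C)C)C(=O)Cl | intermediate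
7 | ethoxyacetylene (ethoxyethyne) | CCOC#C | starting material
8 | isobutyraldehyde (2-methylpropanal) | CC(C)C=O | starting material
9 | lithium ethoxyacetylide | CCOC#C[Li] | intermediate
10 | lithium 1-ethoxy-4-methylpent-1-yn-3-olate (racemic) | CCOC#CC([O-])C(C)C.[Li+] | intermediate
11 | triethyl[(1-ethoxy-4-methylpent-1-yn-3-yl)oxy]silane (racemic) | CCOC#CC(O[Si](CC)(CC)CC)C(C)C | intermediate
12 | diprenylketene, 5-methyl-2-(3-methylbut-2-enyl)hexa-1,4-dien-1-one | CC(C)=CCC(CC=C(C)C)=C=O | intermediate
13 | 3-ethoxy-4,4-bis(3-methylbut-2-enyl)-2-[2-methyl-1-(triethylsilyloxy)propyl]cyclobut-2-en-1-one (racemic) | CCOC1=C(C(O[Si](CC)(CC)CC)C(C)C)C(=O)C1(CC=C(C)C)CC=C(C)C | intermediate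
14 | ethyl 4-methylpent-3-enoate | CCOC(=O)CC=C(C)C | starting material
15 | lithium 1,1-dibromo-2-ethoxy-5-methylhex-4-en-2-olate (racemic) | CCOC([O-])(CC=C(C)C)C(Br)Br.[Li+] | intermediate
16 | lithium 5-methylhex-4-en-1-yn-1-olate (ynolate) | [Li+].[O-]C#CCC=C(C)C | intermediate
17 | triisopropyl(5-methylhex-4-en-1-ynyloxy)silane | CC(C)=CCC#CO[Si](C(C)C)(C(C)C)C(C)C | intermediate
18 | vinylketene, 3-ethoxy-7-methyl-4-(3-methylbut-2-enyl)-2-[2-methyl-1-(triethylsilyloxy)propyl]octa-1,3,6-trien-1-one (racemic) | O=C=C(C(O[Si](CC)(CC)CC)C(C)C)C(OCC)=C(CC=C(C)C)CC=C(C)C | intermediate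
19 | 4-vinylcyclobutenone, 4-[1-ethoxy-5-methyl-2-(3-methylbut-2-enyl)hexa-1,4-dienyl]-2-(3-methylbut-2-enyl)-4-[2-methyl-1-(triethylsilyloxy)propyl]-3-(triisopropylsilyloxy)cyclobut-2-en-1-one (diastereomer mixture, racemic) | O=C1C(CC=C(C)C)=C(O[Si](C(C)C)(C(C)C)C(C)C)C1(C(O[Si](CC)(CC)CC)C(C)C)C(OCC)=C(CC=C(C)C)CC=C(C)C | intermediate
20 | dienylketene, (3E)-5-ethoxy-9-methyl-2,6-bis(3-methylbut-2-enyl)-4-[2-methyl-1-(triethylsilyloxy)propyl]-3-(triisopropylsilyloxy)deca-1,3,5,8-tetraen-1-one (ketene carbon and ethoxyvinyl group cis; racemic) | O=C=C(CC=C(C)C)/C(O[Si](C(C)C)(C(C)C)C(C)C)=C(/C(O[Si](CC)(CC)CC)C(C)C)C(OCC)=C(CC=C(C)C)CC=C(C)C | intermediate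
21 | 5-ethoxy-2,6,6-tris(3-methylbut-2-enyl)-4-[2-methyl-1-(triethylsilyloxy)propyl]-3-(triisopropylsilyloxy)cyclohexa-2,4-dien-1-one (racemic) | O=C1C(CC=C(C)C)=C(O[Si](C(C)C)(C(C)C)C(C)C)C(C(O[Si](CC)(CC)CC)C(C)C)=C(OCC)C1(CC=C(C)C)CC=C(C)C | intermediate
22 | 5-ethoxy-3-hydroxy-4-(1-hydroxy-2-methylpropyl)-2,6,6-tris(3-methylbut-2-enyl)cyclohexa-2,4-dien-1-one (racemic) | O=C1C(CC=C(C)C)=C(O)C(C(O)C(C)C)=C(OCC)C1(CC=C(C)C)CC=C(C)C | intermediate
23 | 5-ethoxy-3-hydroxy-4-(2-methylpropanoyl)-2,6,6-tris(3-methylbut-2-enyl)cyclohexa-2,4-dien-1-one | O=C1C(CC=C(C)C)=C(O)C(C(=O)C(C)C)=C(OCC)C1(CC=C(C)C)CC=C(C)C | intermediate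
24 | colupulone, 3,5-dihydroxy-2-(2-methylpropanoyl)-4,6,6-tris(3-methylbut-2-enyl)cyclohexa-2,4-dien-1-one (achiral) | CC(C)=CCC1=C(O)C(CC=C(C)C)(CC=C(C)C)C(=O)C(C(=O)C(C)C)=C1O | target

Total step count: 10. Longest linear sequence: 8 steps (steps 1, 2, 3, 5, 7, 8, 9, 10, from diethyl malonate); steps 4 and 6 are one-step branches.

Steps most likely to fail

Step 7. Vinylketene 18 is α-branched and donor-substituted, so its bimolecular [2+2] may be slow. It could then be consumed by intramolecular [2+2] onto its own cis prenyl alkene or by a 1,5-hydrogen shift. Prolonged heating could also move a prenyl group of 21 by a [3,3] shift. The fallback uses known chemistry, sets out from prenyl bromide 2 and returns to the route at 24. Phloroglucinol is C-acylated with isobutyryl chloride (AlCl3, PhNO2/CH2Cl2) to 2-methyl-1-(2,4,6-trihydroxyphenyl)propan-1-one F1. F1 is then C-prenylated three times with 2 (NaOMe, MeOH, 0 °C), the second alkylation at one ring carbon dearomatising the ring, which should give colupulone 24 directly.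

Step 9. The periodinane could attack the enolised β-dicarbonyl unit (C2/C1/C6) and oxidise C1 in competition with the carbinol, or the acetic acid formed could ionise the carbinol. The fallback sets out from 22 and returns at 24, and it oxidises with the ring oxygens capped. The acidic enol is silylated selectively (iPr3SiCl, Et3N, CH2Cl2, 0 °C; the hindered carbinol should not react) to 5-ethoxy-4-(1-hydroxy-2-methylpropyl)-2,6,6-tris(3-methylbut-2-enyl)-3-(triisopropylsilyloxy)cyclohexa-2,4-dien-1-one F2. Dess–Martin oxidation of this neutral alcohol should give 5-ethoxy-4-(2-methylpropanoyl)-2,6,6-tris(3-methylbut-2-enyl)-3-(triisopropylsilyloxy)cyclohexa-2,4-dien-1-one F3. Aqueous LiOH in THF then removes the silyl group and the ethyl group in one operation to give 24.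

Step 6. The β,γ-unsaturated ester could be enolised by the lithium carbenoid or amide instead of undergoing addition, and the ynolate could be silylated on carbon. The fallback sets out from 2 and returns at 17. Coupling of 2 with ethynylmagnesium bromide (CuCl cat., THF) gives 5-methylhex-4-en-1-yne F4. Its lithium acetylide is oxidised by lithium tert-butyl peroxide (LiN(SiMe3)2, t-BuOOH, THF, −78 → 0 °C) to ynolate 16, which is silylated with iPr3SiCl as in step 6 to give 17.

Further compounds
F1 | step 7 | 2-methyl-1-(2,4,6-trihydroxyphenyl)propan-1-one | CC(C)C(=O)c1c(O)cc(O)cc1O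
F2 | step 9 | 5-ethoxy-4-(1-hydroxy-2-methylpropyl)-2,6,6-tris(3-methylbut-2-enyl)-3-(triisopropylsilyloxy)cyclohexa-2,4-dien-1-one (racemic) | O=C1C(CC=C(C)C)=C(O[Si](C(C)C)(C(C)C)C(C)C)C(C(O)C(C)C)=C(OCC)C1(CC=C(C)C)CC=C(C)C
F3 | step 9 | 5-ethoxy-4-(2-methylpropanoyl)-2,6,6-tris(3-methylbut-2-enyl)-3-(triisopropylsilyloxy)cyclohexa-2,4-dien-1-one | O=C1C(CC=C(C)C)=C(O[Si](C(C)C)(C(C)C)C(C)C)C(C(=O)C(C)C)=C(OCC)C1(CC=C(C)C)CC=C(C)C
F4 | step 6 | 5-methylhex-4-en-1-yne | CC(C)=CCC#C
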